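## Retrosynthetic overview

1. Feature: in ring C, the atoms O1–C8a–C4a–C4 are the 1-oxadiene of an ortho-quinone methide of ring A. C2–C3, with ring B on C3, is the two-carbon unit of an arylacetic acid. C3 is the only stereocentre.
2. Key disconnection: C3–C4 and O1–C2 of the (3S)-3-aryl-dihydrocoumarin 22. It is made by a carbene-catalysed formal [4+2] of silyloxybenzyl bromide 7 with acyl imidazole 19. Ring C is the only ring formed, since rings A and B are bought.
3. Ring A piece: 2-methoxyresorcinol is formylated, benzylated at O4, silylated, reduced and brominated.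
4. Ring B piece: syringol is converted to its benzyl ether and then to the mirror-symmetric dibromide. One Li/Br exchange, oxidation and methylation follow, so the oxygen pattern is fixed by symmetry. Malonate arylation, decarboxylation and CDI complete the piece.
5. Endgame: the lactone C2=O is taken to the lactol and then to CH2 by ionic hydrogenation, and both benzyl ethers are hydrogenolysed.

Key step: step 13

Assumption: step 13 is expected to give (3S) with the cis-fused triazolium salt of the appropriate handedness, stereo-free SMILES Cc1cc(C)c(c(C)c1)-[n+]1cn2c(n1)COC1Cc3ccccc3C12.F[B-](F)(F)F; the configuration of 22 is to be checked on the first run, which settles the choice between the two equally available enantiomers of the salt.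

## Route

Step 1
Reactants: 1 2-methoxyresorcinol
Product: 3 2,4-dihydroxy-3-methoxybenzaldehyde, via aryl iminium chloride 2 (not isolated)
Conditions: POCl3, DMF, MeCN, −15 °C → rt; then H2O, 50 °C
Reagents that add atoms: N,N-dimethylformamide CN(C)C=O (formyl carbon); water O (aldehyde oxygen)
Why: Vilsmeier–Haack formylation, as practised on resorcinol itself: the two equivalent positions ortho to one hydroxyl and para to the other are by far the most nucleophilic, and the iminium group of 2 deactivates the ring against a second attack, so hydrolysis should give one mono-aldehyde.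

Step 2
Reactants: 3 2,4-dihydroxy-3-methoxybenzaldehyde
Product: 4 4-(benzyloxy)-2-hydroxy-3-methoxybenzaldehyde
Conditions: BnBr (1.05 equiv), NaHCO3, MeCN, reflux
Reagents that add atoms: benzyl bromide BrCc1ccccc1
Why: Regioselective Williamson etherification: the 2-OH is held in a hydrogen bond to the formyl oxygen while the para-OH is the more acidic one, so a weak base should ionise and benzylate only O4 (the later O7).

Step 3
Reactants: 4 4-(benzyloxy)-2-hydroxy-3-methoxybenzaldehyde
Product: 5 4-(benzyloxy)-2-[(tert-butyldimethylsilyl)oxy]-3-methoxybenzaldehyde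
Conditions: TBSCl, imidazole, DMAP (cat.), DMF, rt
Reagents that add atoms: tert-butyldimethylsilyl chloride CC(C)(C)[Si](C)(C)Cl
Why: Imidazole-promoted O-silylation in DMF, which is known to overcome the hydrogen bond and the two ortho neighbours in 3-alkoxysalicylaldehydes.

Step 4
Reactants: 5 4-(benzyloxy)-2-[(tert-butyldimethylsilyl)oxy]-3-methoxybenzaldehyde
Product: 6 {4-(benzyloxy)-2-[(tert-butyldimethylsilyl)oxy]-3-methoxyphenyl}methanol
Conditions: NaBH4, THF–MeOH (10:1), 0 °C, short contact; aq. NH4Cl
Reagents that add atoms: none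
Why: Borohydride reduction of the aldehyde: in the cold protic medium the alkoxide is protonated at once, which suppresses the phenol-to-benzyl O→O silyl shift, and no other group is reducible.

Step 5
Reactants: 6 {4-(benzyloxy)-2-[(tert-butyldimethylsilyl)oxy]-3-methoxyphenyl}methanol
Product: 7 4-(benzyloxy)-2-[(tert-butyldimethylsilyl)oxy]-3-methoxybenzyl bromide
Conditions: CBr4, PPh3, CH2Cl2, −20 → 0 °C; pentane trituration, filtration, kept cold and used at once
Reagents that add atoms: carbon tetrabromide BrC(Br)(Br)Br
Why: The Appel bromination runs under neutral conditions that spare the aryl silyl ether and both ether types, and because the bromide carries an ortho and a para oxygen donor it is labile and is only filtered, not chromatographed.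

Step 6
Reactants: 8 2,6-dimethoxyphenol (syringol)
Product: 9 2-(benzyloxy)-1,3-dimethoxybenzene
Conditions: BnBr, K2CO3, DMF, 60 °C
Reagents that add atoms: benzyl bromide BrCc1ccccc1
Why: Williamson etherification of the flanked but acidic phenol, in which the benzyl group marks the oxygen that becomes the free 3'-OH.

Step 7
Reactants: 9 2-(benzyloxy)-1,3-dimethoxybenzene
Product: 10 3-(benzyloxy)-1,5-dibromo-2,4-dimethoxybenzene
Conditions: NBS (2.1 equiv), MeCN, 0 → 40 °C, dark
Reagents that add atoms: N-bromosuccinimide O=C1CCC(=O)N1Br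
Why: Electrophilic aromatic bromination: as in 1,2,3-trialkoxybenzenes, the outer methoxy groups direct first to one and then to the other position that is ortho to one OMe and para to the other, whereas the third free position is only para to the twisted central ether, so the mirror-symmetric dibromide should result.

Step 8
Reactants: 10 3-(benzyloxy)-1,5-dibromo-2,4-dimethoxybenzene
Product: 13 3-(benzyloxy)-5-bromo-2,4-dimethoxyphenol, via aryllithium 11 (not isolated), via dimethyl arylboronate 12 (not isolated)
Conditions: n-BuLi (1.0 equiv), THF, −78 °C; B(OMe)3, −78 °C → rt; AcOH, 30% H2O2, 0 °C → rt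
Reagents that add atoms: hydrogen peroxide OO (phenol oxygen); n-butyllithium [Li]CCCC (lithium of 11 only); trimethyl borate COB(OC)OC (boron unit of 12 only)
Why: Lithium–bromine exchange, borylation and peroxide oxidation of the aryl boronate: the two C–Br bonds of 10 are mirror images, so one equivalent of n-BuLi gives a single aryllithium and the fourth oxygen arrives without any regiochemical choice, a choice that bromination of 2-benzyloxy-1,3,4-trimethoxybenzene (para-OMe against para-OBn) could not make.

Step 9
Reactants: 13 3-(benzyloxy)-5-bromo-2,4-dimethoxyphenol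
Product: 14 3-(benzyloxy)-1-bromo-2,4,5-trimethoxybenzene
Conditions: MeI, K2CO3, acetone, reflux
Reagents that add atoms: iodomethane CI
Why: Williamson O-methylation of the only free phenol completes the 2,4,5-trimethoxy-3-benzyloxy pattern of ring B.

Step 10
Reactants: 14 3-(benzyloxy)-1-bromo-2,4,5-trimethoxybenzene; 15 diethyl malonate
Product: 16 diethyl 2-[3-(benzyloxy)-2,4,5-trimethoxyphenyl]malonate
Conditions: Pd2(dba)3 (cat.), P(t-Bu)3·HBF4 (cat.), K3PO4, toluene, 90 °C
Reagents that add atoms: none
Why: Palladium-catalysed α-arylation of a malonate (Buchwald–Hartwig-type enolate arylation): the bulky, electron-rich phosphine allows oxidative addition into the electron-rich, mono-ortho-substituted C–Br bond, and the acidic product resists a second arylation.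

Step 11
Reactants: 16 diethyl 2-[3-(benzyloxy)-2,4,5-trimethoxyphenyl]malonate
Product: 18 [3-(benzyloxy)-2,4,5-trimethoxyphenyl]acetic acid, via arylmalonic acid 17 (not isolated)
Conditions: NaOH, EtOH–H2O, reflux; 2 M HCl, 0 °C, extraction; crude diacid, toluene, 110 °C
Reagents that add atoms: sodium hydroxide [Na+].[OH-] (carboxyl oxygen)
Why: Saponification followed by thermal decarboxylation of the arylmalonic acid through the usual cyclic transition state, with benzyl and methyl ethers inert to both operations.

Step 12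
Reactants: 18 [3-(benzyloxy)-2,4,5-trimethoxyphenyl]acetic acid
Product: 19 1-{[3-(benzyloxy)-2,4,5-trimethoxyphenyl]acetyl}imidazole
Conditions: CDI (1.1 equiv), THF, rt
Reagents that add atoms: 1,1'-carbonyldiimidazole O=C(n1ccnc1)n1ccnc1
Why: Carboxyl activation with carbonyldiimidazole, driven by loss of CO2, gives the isolable N-acyl imidazole without a strong base.

Step 13
Reactants: 7 4-(benzyloxy)-2-[(tert-butyldimethylsilyl)oxy]-3-methoxybenzyl bromide; 19 1-{[3-(benzyloxy)-2,4,5-trimethoxyphenyl]acetyl}imidazole
Product: 22 (3S)-7-(benzyloxy)-3-[3-(benzyloxy)-2,4,5-trimethoxyphenyl]-8-methoxy-3,4-dihydro-2H-chromen-2-one, via o-quinone methide 20 (not isolated), via azolium enolate 21 (not isolated)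
Conditions: N-mesityl cis-aminoindanol-derived triazolium BF4 (15 mol %, enantiomer that delivers (3S)-22), CsF (2.5 equiv), 18-crown-6 (0.5 equiv), 4 Å MS, THF, −10 °C, 7 (1.5 equiv) added over several hours; AcOH quench at −10 °C
Reagents that add atoms: none
Why: Fluoride takes the silyl group off 7 and the phenoxide expels bromide in a 1,4-elimination to give methide 20, while the free carbene displaces imidazole from 19 and loss of the acidified benzylic proton gives the Z-azolium enolate 21. The enolate carbon (C3) adds in Michael fashion to the exocyclic methylene (C4) of 20, which restores the aromaticity of ring A, and the liberated phenoxide O1 then attacks the azolium-bound carbonyl C2 in a 6-exo-trig acyl substitution that closes ring C and frees the carbene. The closest known reaction type is the carbene-catalysed formal [4+2] annulation of acyl imidazoles with fluoride-generated ortho-quinone methides (azolium enolate hetero-Diels–Alder chemistry). C3 is the only new stereocentre, and it is fixed by the fused aminoindanol backbone, whose indane wall covers one face of the planar enolate so that C4 is delivered to the open face. The step needs cross-reaction to win over methide dimerisation and needs 22 not to re-enolise: the C7 oxygen para to C4 tames 20, sparingly soluble CsF releases it slowly and keeps it dilute, its unsubstituted terminus allows only one regiochemical mode, and the 2'-methoxy group twists ring B out of the enolate plane and so lowers the kinetic acidity of H3 in the product.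

Step 14
Reactants: 22 (3S)-7-(benzyloxy)-3-[3-(benzyloxy)-2,4,5-trimethoxyphenyl]-8-methoxy-3,4-dihydro-2H-chromen-2-one
Product: 23 (3S)-7-(benzyloxy)-3-[3-(benzyloxy)-2,4,5-trimethoxyphenyl]-8-methoxy-3,4-dihydro-2H-chromen-2-ol (both C2 epimers)
Conditions: DIBAL-H (1.1 equiv), CH2Cl2, −78 °C; MeOH, then aq. Rochelle salt; crude product used without chromatography
Reagents that add atoms: none
Why: Partial reduction of a lactone with DIBAL-H: at −78 °C the aluminium hemiacetal persists, so reduction should stop at the chroman-2-ol, and the Lewis acidic, non-basic reagent leaves H3 untouched while C2 becomes an inconsequential anomeric mixture.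

Step 15
Reactants: 23 (3S)-7-(benzyloxy)-3-[3-(benzyloxy)-2,4,5-trimethoxyphenyl]-8-methoxy-3,4-dihydro-2H-chromen-2-ol
Product: 25 (3S)-7-(benzyloxy)-3-[3-(benzyloxy)-2,4,5-trimethoxyphenyl]-8-methoxy-3,4-dihydro-2H-chromene, via oxocarbenium ion 24 (not isolated)
Conditions: Et3SiH (5 equiv, present from the start), BF3·OEt2 (2 equiv), CH2Cl2, −78 → −40 °C; aq. NaHCO3
Reagents that add atoms: none
Why: Ionic hydrogenation (Lewis acid/silane deoxygenation of a lactol): BF3 ionises the anomeric C–O bond, and the excess silane should trap cation 24 at −78 °C faster than the cation can lose H3, so C3 should keep its configuration.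

Step 16
Reactants: 25 (3S)-7-(benzyloxy)-3-[3-(benzyloxy)-2,4,5-trimethoxyphenyl]-8-methoxy-3,4-dihydro-2H-chromene
Product: 26 (3S)-3-(3-hydroxy-2,4,5-trimethoxyphenyl)-8-methoxy-3,4-dihydro-2H-chromen-7-ol (CNP0201239.1)
Conditions: H2 (1 atm), 10% Pd/C, EtOAc–EtOH, rt
Reagents that add atoms: none
Why: Catalytic hydrogenolysis cleaves both O-benzyl bonds, whereas the chroman O1–C2 bond is not benzylic and C3 bears no leaving group, so the (3S)-isoflavan should be released unchanged.

## Compound list

1 | 2-methoxyresorcinol | COc1c(O)cccc1O | starting material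
2 | (2,4-dihydroxy-3-methoxybenzylidene)dimethyliminium chloride | C[N+](C)=Cc1ccc(O)c(OC)c1O.[Cl-] | intermediate
3 | 2,4-dihydroxy-3-methoxybenzaldehyde | COc1c(O)ccc(C=O)c1O | intermediate
4 | 4-(benzyloxy)-2-hydroxy-3-methoxybenzaldehyde | COc1c(OCc2ccccc2)ccc(C=O)c1O | intermediate
5 | 4-(benzyloxy)-2-[(tert-butyldimethylsilyl)oxy]-3-methoxybenzaldehyde | COc1c(OCc2ccccc2)ccc(C=O)c1O[Si](C)(C)C(C)(C)C | intermediate
6 | {4-(benzyloxy)-2-[(tert-butyldimethylsilyl)oxy]-3-methoxyphenyl}methanol | OCc1ccc(OCc2ccccc2)c(OC)c1O[Si](C)(C)C(C)(C)C | intermediate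
7 | 4-(benzyloxy)-2-[(tert-butyldimethylsilyl)oxy]-3-methoxybenzyl bromide | BrCc1ccc(OCc2ccccc2)c(OC)c1O[Si](C)(C)C(C)(C)C | intermediate
8 | 2,6-dimethoxyphenol (syringol) | COc1cccc(OC)c1O | starting material
9 | 2-(benzyloxy)-1,3-dimethoxybenzene | COc1cccc(OC)c1OCc1ccccc1 | intermediate
10 | 3-(benzyloxy)-1,5-dibromo-2,4-dimethoxybenzene | COc1c(Br)cc(Br)c(OC)c1OCc1ccccc1 | intermediate
11 | [3-(benzyloxy)-5-bromo-2,4-dimethoxyphenyl]lithium | COc1c([Li])cc(Br)c(OC)c1OCc1ccccc1 | intermediate
12 | dimethyl [3-(benzyloxy)-5-bromo-2,4-dimethoxyphenyl]boronate | COB(OC)c1cc(Br)c(OC)c(OCc2ccccc2)c1OC | intermediate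
13 | 3-(benzyloxy)-5-bromo-2,4-dimethoxyphenol | COc1c(O)cc(Br)c(OC)c1OCc1ccccc1 | intermediate
14 | 3-(benzyloxy)-1-bromo-2,4,5-trimethoxybenzene | COc1cc(Br)c(OC)c(OCc2ccccc2)c1OC | intermediate
15 | diethyl malonate | CCOC(=O)CC(=O)OCC | starting material
16 | diethyl 2-[3-(benzyloxy)-2,4,5-trimethoxyphenyl]malonate | CCOC(=O)C(C(=O)OCC)c1cc(OC)c(OC)c(OCc2ccccc2)c1OC | intermediate
17 | 2-[3-(benzyloxy)-2,4,5-trimethoxyphenyl]malonic acid | OC(=O)C(C(=O)O)c1cc(OC)c(OC)c(OCc2ccccc2)c1OC | intermediate
18 | [3-(benzyloxy)-2,4,5-trimethoxyphenyl]acetic acid | COc1cc(CC(=O)O)c(OC)c(OCc2ccccc2)c1OC | intermediate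
19 | 1-{[3-(benzyloxy)-2,4,5-trimethoxyphenyl]acetyl}imidazole | COc1cc(CC(=O)n2ccnc2)c(OC)c(OCc2ccccc2)c1OC | intermediate
20 | 3-(benzyloxy)-2-methoxy-6-methylidenecyclohexa-2,4-dien-1-one (o-quinone methide) | C=C1C=CC(OCc2ccccc2)=C(OC)C1=O | intermediate
21 | (Z)-2-[3-(benzyloxy)-2,4,5-trimethoxyphenyl]-1-[cis-2-mesityl-5a,10b-dihydro-4H,6H-indeno[2,1-b][1,2,4]triazolo[4,3-d][1,4]oxazin-2-ium-1-yl]ethen-1-olate (azolium enolate; catalyst configuration not encoded in the SMILES) | COc1cc(/C=C(\[O-])c5n6c(n[n+]5-c7c(C)cc(C)cc7C)COC8Cc9ccccc9C86)c(OC)c(OCc2ccccc2)c1OC | intermediate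
22 | (3S)-7-(benzyloxy)-3-[3-(benzyloxy)-2,4,5-trimethoxyphenyl]-8-methoxy-3,4-dihydro-2H-chromen-2-one | COc1cc([C@H]2C(=O)Oc3c(ccc(OCc4ccccc4)c3OC)C2)c(OC)c(OCc2ccccc2)c1OC | intermediate
23 | (3S)-7-(benzyloxy)-3-[3-(benzyloxy)-2,4,5-trimethoxyphenyl]-8-methoxy-3,4-dihydro-2H-chromen-2-ol, C2 epimers | COc1cc([C@H]2C(O)Oc3c(ccc(OCc4ccccc4)c3OC)C2)c(OC)c(OCc2ccccc2)c1OC | intermediate
24 | (3S)-7-(benzyloxy)-3-[3-(benzyloxy)-2,4,5-trimethoxyphenyl]-8-methoxy-3,4-dihydrochromenylium (oxocarbenium ion) | COc1cc([C@H]2C=[O+]c3c(ccc(OCc4ccccc4)c3OC)C2)c(OC)c(OCc2ccccc2)c1OC | intermediate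
25 | (3S)-7-(benzyloxy)-3-[3-(benzyloxy)-2,4,5-trimethoxyphenyl]-8-methoxy-3,4-dihydro-2H-chromene | COc1cc([C@H]2COc3c(ccc(OCc4ccccc4)c3OC)C2)c(OC)c(OCc2ccccc2)c1OC | intermediate
26 | (3S)-3-(3-hydroxy-2,4,5-trimethoxyphenyl)-8-methoxy-3,4-dihydro-2H-chromen-7-ol | COc1cc([C@H]2COc3c(ccc(O)c3OC)C2)c(OC)c(O)c1OC | target

## Step count and risks

Total step count: 16.
Longest linear sequence: 11 steps (steps 6–16, from 8 to 26).

**Step 13.**
- Risk: the enolate face may be shielded incompletely. Fluoride or imidazole may re-enolise the α-aryl lactone once it has formed. The methide may be drained by self-dimerisation or by addition of imidazole or of the carbene.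
- Fallback: auxiliary control in place of catalyst control, from 19 and 7 back to 22. Acyl imidazole 19 acylates lithiated (S)-4-benzyloxazolidin-2-one (THF, −78 → 0 °C) to give (4S)-4-benzyl-3-{[3-(benzyloxy)-2,4,5-trimethoxyphenyl]acetyl}-1,3-oxazolidin-2-one F1. Its chelated sodium Z-enolate (NaHMDS, THF, −78 °C) is alkylated by bromide 7 on the face away from the auxiliary benzyl group. This Evans alkylation makes the same C3–C4 bond and gives the (2S)-2,3-diarylpropanoyl imide F2. LiOH/H2O2 (THF–H2O, 0 °C) removes the auxiliary to give the (2S)-silyloxy acid F3. Et3N·3HF (THF, rt) then frees the (2S)-phenol acid F4. Catalytic p-TsOH with molecular sieves in toluene closes O1–C2 by acid-catalysed lactonisation, in a medium free of base, and gives 22.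

**Step 15.**
- Risk: deprotonation of the cation at C3 followed by re-protonation would erode the configuration at C3. Opening of the lactol to its enolisable hydroxy aldehyde tautomer would do the same. Over-reduction in step 14 would also lower throughput.
- Fallback: from 22 back to 25, bypassing steps 14 and 15. LiAlH4 (THF, −20 → 0 °C) reduces the lactone fully to 3-(benzyloxy)-6-{(2S)-2-[3-(benzyloxy)-2,4,5-trimethoxyphenyl]-3-hydroxypropyl}-2-methoxyphenol F5, in which C3 is flanked only by sp3 carbons. An intramolecular Mitsunobu etherification (PPh3, DIAD, THF, 0 °C → rt) follows, with the phenol as the acidic partner and a 6-exo-tet displacement at the primary carbon. It re-forms O1–C2 and gives 25. Any over-reduced material from step 14 is this same compound and can be fed in here.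

**Step 5.**
- Risk: the bromide is activated by an ortho and a para oxygen donor. It may ionise on concentration, on silica or on storage, which leads to self-alkylation and hydrolysis before it reaches the key step.
- Fallback: from 6 back to 22. Acetylation (Ac2O, pyridine, DMAP cat., CH2Cl2, 0 °C) gives 4-(benzyloxy)-2-[(tert-butyldimethylsilyl)oxy]-3-methoxybenzyl acetate F6, which should tolerate chromatography and storage. Under the conditions of step 13, run at 0 °C to rt, fluoride desilylation is followed by 1,4-elimination of acetate, assisted by the para oxygen donor. This delivers the same methide 20 and hence 22.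

## Further compounds

F1 | step 13 | (4S)-4-benzyl-3-{[3-(benzyloxy)-2,4,5-trimethoxyphenyl]acetyl}-1,3-oxazolidin-2-one | COc1cc(CC(=O)N2[C@@H](Cc3ccccc3)COC2=O)c(OC)c(OCc2ccccc2)c1OC
F2 | step 13 | (4S)-4-benzyl-3-{(2S)-3-{4-(benzyloxy)-2-[(tert-butyldimethylsilyl)oxy]-3-methoxyphenyl}-2-[3-(benzyloxy)-2,4,5-trimethoxyphenyl]propanoyl}-1,3-oxazolidin-2-one | COc1cc([C@H](Cc2ccc(OCc3ccccc3)c(OC)c2O[Si](C)(C)C(C)(C)C)C(=O)N2[C@@H](Cc3ccccc3)COC2=O)c(OC)c(OCc2ccccc2)c1OC
F3 | step 13 | (2S)-3-{4-(benzyloxy)-2-[(tert-butyldimethylsilyl)oxy]-3-methoxyphenyl}-2-[3-(benzyloxy)-2,4,5-trimethoxyphenyl]propanoic acid | COc1cc([C@H](Cc2ccc(OCc3ccccc3)c(OC)c2O[Si](C)(C)C(C)(C)C)C(=O)O)c(OC)c(OCc2ccccc2)c1OC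
F4 | step 13 | (2S)-3-[4-(benzyloxy)-2-hydroxy-3-methoxyphenyl]-2-[3-(benzyloxy)-2,4,5-trimethoxyphenyl]propanoic acid | COc1cc([C@H](Cc2ccc(OCc3ccccc3)c(OC)c2O)C(=O)O)c(OC)c(OCc2ccccc2)c1OC
F5 | step 15 | 3-(benzyloxy)-6-{(2S)-2-[3-(benzyloxy)-2,4,5-trimethoxyphenyl]-3-hydroxypropyl}-2-methoxyphenol | COc1cc([C@H](Cc2ccc(OCc3ccccc3)c(OC)c2O)CO)c(OC)c(OCc2ccccc2)c1OC
F6 | step 5 | 4-(benzyloxy)-2-[(tert-butyldimethylsilyl)oxy]-3-methoxybenzyl acetate | CC(=O)OCc1ccc(OCc2ccccc2)c(OC)c1O[Si](C)(C)C(C)(C)C
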